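## Structural features

The target is a germacranolide: a ten-membered carbocycle (C1–C10) with a trisubstituted 1(10)Z alkene and a trisubstituted 4E alkene in a 1,5-relationship, and a trans-fused α-methylene-γ-butyrolactone across C6–C7 (O on C6, C11–C13 on C7). Four stereocentres stand in a row, C6–C7–C8–C9: O6 and C11 are trans, the C8 ester is cis to C11, and the C9 hydroxyl is erythro (cis on the ring) to the C8 ester. A fifth, isolated centre is the quaternary epoxide carbon of the (R)-3,4-epoxy-3-methylbutanoyl group on O8. Fragile groups are the α-methylene lactone (acceptor for amines, thiols, alkoxides and hydride), the 1,5-diene (Cope rearrangement on heating, transannular cyclisation in acid), the β,γ-epoxy ester (E1cB opening in base, lactonisation in acid) and the vicinal hydroxy ester (acyl shift from O8 to O9). The real difficulty is a medium ring with one Z and one E alkene beside four contiguous stereocentres, together with the need to tell O8 from O9 at the end. The feature exploited is that C1–C4 with C5 and C10 are the cycloreversion pattern of a bicyclo[2.2.0]hexane, while ring C5–C10 with C14 and C11–C13 is the carbon skeleton of carvone with C7 already set. On that enone C9 is the carbonyl carbon, C8 the α′-position and C6 the γ-position.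

## Logic of the disconnections

21 to 20: the C9–H bond is removed, so the carbinol becomes a ketone. This keeps O8 and O9 different in oxidation level until the last step and gives the enone that the photochemistry needs. One stereocentre is removed. The forward step must reduce 1,2 with 8,9-erythro selectivity and leave the lactone, the epoxide and the ester position alone.

20 to 16 and 19: the acyl C–O bond at O8 is cut. The epoxy acyl group is base- and heat-sensitive and should not pass the thermolysis. This makes the route convergent and hands the remote epoxide centre to a separate two-step branch. The forward step must acylate a hindered α-hydroxy ketone without epimerising C8 or opening the epoxide.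

19 to 18 to 17: the carboxyl is taken back to the primary alcohol and the two epoxide C–O bonds to the alkene. This gives a C5 commodity alcohol. The demand is an enantioselective epoxidation of a 1,1-disubstituted homoallylic alcohol.

16 to 15: the O8–Si bond is restored. The silyl ether serves as protecting group, as face-directing group in the photoaddition and as a volatility aid in the thermolysis. Its removal must be non-basic.

15 to 14: C1–C4 and C5–C10 are reconnected. Both ring alkenes are thus products of one strain-driven cycloreversion, and the ten-membered ring shrinks to a six-membered ring carrying a bicyclo[2.2.0]hexane. The E/Z problem becomes a question of relative configuration in 14. The forward step needs the right partition of the 1,4-diyl and a contact time too short for Cope rearrangement.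

14 to 11 and 13: C5–C4 and C10–C1 are cut (key step). Two skeletal bonds and one ring are removed, leaving an enone and a C5 alkene. The forward step needs head-to-tail orientation, cis ring fusion and the correct enone face.

13 to 12: a double-bond shift from the commercial exocyclic isomer. The demand is only that the isomers be separated before the photoaddition.

11 to 9 to 8: the C8–O bond is cut. Oxygenation is placed after lactone formation, because the trans-fused lactone locks the ring and makes axial attack at C8 deliver the oxygen cis to C11 directly. No inversion step is then needed.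

8 to 5 to 4: the C6–O bond and the lactone acyl C–O bond are cut. Oxygen is brought in from outside, anti to the C7 side chain, which is the only way to a trans fusion. The lactone then closes by acyl substitution. The demand is γ- rather than α′-enolisation and anti facial selectivity.

4 to 3 to 2 to 1: C12 is taken down from acid to methyl. The forward steps must functionalise the isopropenyl methyl without touching the enone.

## Other disconnections considered

Alternative 1: The cut is C8–C9. In the forward sense dialdehyde A1, with the lactone saturated at C11, is treated with SmI2; the ketyl of one formyl group adds to the other and closes the ring as diol A2.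
- In its favour: ring closure and both carbinol centres come in one mild, low-temperature step. Both alkene geometries are fixed beforehand by acyclic olefination. On that point it is better than the chosen plan, where the geometry depends on how a diyl partitions.
- Against it here: SmI2 reduces α-methylene lactones, so C13 must be added afterwards on a diol-bearing ten-membered ring. The C9 aldehyde is a conjugated Z-enal whose ketyl can couple through C1. Up to four diols can form and only one is wanted. C7 in A1 is α to a formyl group and can epimerise. A2 carries two free secondary hydroxyls that must be told apart before acylation.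
- Comparison: the chosen plan keeps O8 and O9 different by oxidation level to the last step and brings methyls, lactone and methylene through ring formation intact. Mechanistically A2 arises by intramolecular radical–carbonyl coupling against entropy, whereas 15 arises by strain release. A1 needs a long linear assembly, so the chosen plan is clearly shorter.

Alternative 2: The cut is C2–C3, paired with cleavage of C5–C10. The potassium alkoxide of divinylcyclohexanol A3 (KH, 18-crown-6) undergoes an anionic oxy-Cope rearrangement, and the C10 enolate is trapped with PhNTf2 as enol triflate A4.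
- In its favour: it uses the same six-membered ring C5–C10 and the same ring-expansion logic, but runs at low temperature and through a concerted chair transition state. Both are better than a flash thermolysis through a diradical. The cis 8,9-diol is set on a six-membered ring as an acetonide, which is better stereocontrol at C9 than the late reduction of 20.
- Against it here: A4 lacks the C10 methyl (a later cross-coupling), has C12 at the alcohol level and lacks C13. Lactone formation, methylenation, removal of the benzyl-type ether and of the acetonide (acid, on a germacradiene) and differentiation of O8 and O9 all follow ring expansion. A3 requires a cis-selective vinyl addition to a hindered ketone.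
- Comparison: in the chosen plan the skeleton leaves ring expansion four steps from the target. Alternative 2 is the equal in ring-size logic and the better in temperature and in C9 control, but pays with a long endgame.

Alternative 3: The cut is C9–C10. Iodo aldehyde A5 is treated with CrCl2 and catalytic NiCl2; the C10 iodide becomes a carbon nucleophile that adds to the C9 aldehyde and closes the ring as A6.
- In its favour: the conditions tolerate the α-methylene lactone, so the alternative equals the chosen plan in carrying the complete lactone through ring formation. The Z geometry is preset in the alkenyl iodide and transferred with retention. C9 is formed directly as the carbinol, and Felkin-type addition to the α-silyloxy aldehyde should give the needed erythro relationship. On both points it is better than the chosen plan.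
- Against it here: A5 is an open chain with three stereocentres, a Z-trisubstituted alkenyl iodide and an E-trisubstituted alkene, none of which carvone can supply. The closure needs high dilution and excess CrCl2. The α-silyloxy aldehyde can epimerise. A6 has O9 free and O8 silylated, the wrong way round for acylation at O8, so a protecting-group exchange of about three steps follows.
- Comparison: sp2–sp3 C–C closure of an acyclic chain versus cycloreversion of a preformed polycycle. Stereochemical predictability at C9 and C1=C10 favours alternative 3; length favours the chosen plan.

Key step: step 9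

## Route

Assumption: locants are germacrane locants (ring C1–C10, C11–C13 on C7, C14 on C10, C15 on C4); 1-methylcyclobutene is taken as not purchasable and is made in step 8; the photoadduct is carried as the enone-face diastereomer with the new cyclobutane anti to the C8 silyl ether, because the thermolysis geometry is argued to depend on that face.

Step 1
Reactants: 1 (S)-(+)-carvone
Product: 2 (5S)-5-(3-chloroprop-1-en-2-yl)-2-methylcyclohex-2-en-1-one (10-chlorocarvone)
Conditions: Ca(OCl)2, solid CO2, CH2Cl2/H2O, 0 °C
Reagents that add atoms: calcium hypochlorite, [Ca+2].[O-]Cl.[O-]Cl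
Why: Ene-type chlorination by HOCl (released from Ca(OCl)2 by CO2) attacks only the electron-rich 1,1-disubstituted alkene and shifts it, giving the allylic chloride; the conjugated ring alkene is inert and C7 is untouched.

Step 2
Reactants: 2 10-chlorocarvone
Product: 3 2-[(1S)-4-methyl-5-oxocyclohex-3-en-1-yl]prop-2-enal
Conditions: 4-methylmorpholine N-oxide (3 equiv), NaI (cat.), MeCN, 40 °C
Reagents that add atoms: 4-methylmorpholine N-oxide, C[N+]1([O-])CCOCC1
Why: Kornblum-type N-oxide oxidation: the N-oxide oxygen displaces the allylic halide (direct and allylic displacement give the same product because the allyl unit is symmetric) and loss of the amine from the alkoxyammonium ion gives the 2-substituted acrolein.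

Step 3
Reactants: 3 the enal
Product: 4 2-[(1S)-4-methyl-5-oxocyclohex-3-en-1-yl]prop-2-enoic acid
Conditions: NaClO2, NaH2PO4, 2-methyl-2-butene, tBuOH/H2O, 0 °C → rt
Reagents that add atoms: sodium chlorite, [Na+].[O-]Cl=O
Why: Pinnick oxidation takes the conjugated aldehyde to the acrylic acid without touching the enone; the alkene additive scavenges HOCl.

Step 4
Reactants: 4 the acrylic acid
Product: 5 trimethylsilyl 2-[(1R)-4-methyl-5-(trimethylsilyloxy)cyclohexa-2,4-dien-1-yl]prop-2-enoate (linearly conjugated dienol ether; CIP label changes but C7 is unchanged in space; used crude)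
Conditions: TMSCl, NaI, Et3N, MeCN, 0 °C → rt; pentane extraction
Reagents that add atoms: chlorotrimethylsilane, C[Si](C)(C)Cl
Why: Thermodynamic silyl dienol ether formation: silylation by TMSI made in the flask is reversible, so the linearly conjugated 1-silyloxy-1,3-diene (loss of the γ-proton at C6) should prevail over the kinetic cross-conjugated isomer; the acid is masked at the same time as its silyl ester.

Step 5
Reactants: 5 the bis-silyl dienol ether
Product: 8 trans-fused enone lactone (3aS,7aR)-6-methyl-3-methylidene-3a,4-dihydro-1-benzofuran-2,5(3H,7aH)-dione (germacrane locants 6R,7S), via epoxy silyl dienol ether 6 (not isolated), via hydroxy acid 7 (not isolated)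
Conditions: dimethyldioxirane, acetone/CH2Cl2, −78 °C; 0.5 M citric acid, THF, 0 °C; EDC·HCl, DMAP (cat.), CH2Cl2, 0 °C
Reagents that add atoms: dimethyldioxirane, CC1(C)OO1
Why: Vinylogous Rubottom oxidation: the oxidant attacks the γ,δ-double bond of the electron-rich diene from the face away from the C7 side chain, so the new C6–O bond is trans to C11, and the acrylate alkene is too electron-poor to compete. Mild acid unravels the epoxide and both silyl groups to the γ-hydroxy enone acid, which is closed by carbodiimide activation (acyl substitution, C6 untouched) before acid can dehydrate it towards a phenol.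

Step 6
Reactants: 8 the enone lactone
Product: 9 (3aS,7aR)-5-[tert-butyl(dimethyl)silyl]oxy-6-methyl-3-methylidene-3a,7a-dihydro-1-benzofuran-2(3H)-one (cross-conjugated dienol ether C8=C9)
Conditions: TBSOTf, Et3N, CH2Cl2, −78 → 0 °C
Reagents that add atoms: tert-butyldimethylsilyl triflate, CC(C)(C)[Si](C)(C)OS(=O)(=O)C(F)(F)F
Why: Soft enolisation removes the kinetically most accessible α′ proton at C8 and gives the 2-silyloxy diene; the lactone has no α-hydrogen and survives a tertiary amine. The product is kept free of acid and used at once, since loss of the allylic C6 carboxylate would aromatise the ring.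

Step 7
Reactants: 9 the silyl dienol ether
Product: 11 (3aS,4S,7aR)-4-[tert-butyl(dimethyl)silyl]oxy-6-methyl-3-methylidene-3a,4-dihydro-1-benzofuran-2,5(3H,7aH)-dione (germacrane locants 6R,7S,8S; silyl ether axial, cis to C11), via silyloxy epoxide 10 (not isolated)
Conditions: dimethyldioxirane, acetone/CH2Cl2, −78 → −20 °C; CSA (cat.), CH2Cl2, 0 °C
Reagents that add atoms: dimethyldioxirane, CC1(C)OO1
Why: Rubottom oxidation: the silyl enol ether C8=C9 is the most electron-rich alkene, and its epoxide rearranges with 1,4-silyl shift to the α-silyloxy ketone. The trans-fused lactone locks H7 axial and C11 equatorial, so attack anti to the axial C7–H (chair-like, axial bond formation) should place the new C8–O bond axial and cis to C11; an equatorial substituent would also clash with the C13 methylene.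

Step 8
Reactants: 12 methylenecyclobutane
Product: 13 1-methylcyclobutene
Conditions: Na/Al2O3 (cat.), neat, 0 °C → rt; spinning-band distillation
Reagents that add atoms: none
Why: Base-catalysed allylic proton shift equilibrates the exocyclic alkene with the more stable endocyclic trisubstituted isomer; distillation removes residual 12, which would otherwise add to the enone as a competing partner.

Step 9
Reactants: 11 the enone lactone silyl ether; 13 1-methylcyclobutene
Product: 14 cis,anti,cis photoadduct (bicyclo[2.2.0]hexane C1–C4 with C5 and C10, fused at C5–C10 to the lactone-bearing cyclohexanone; C4 on C5 and C1 on C10; cyclobutane on the enone face anti to the C8 silyl ether; C6, C7 and C8 as in 11)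
Conditions: hν (350–366 nm, uranium-glass filter), 13 (10 equiv), degassed CH2Cl2 (0.02 M), −40 °C
Reagents that add atoms: none
Why: Irradiation above 340 nm excites only the enone (n→π*), and after intersystem crossing the twisted triplet is intercepted by the excess alkene to give a triplet 1,4-diradical that closes, after spin inversion, by radical recombination; the closest known reaction type is the intermolecular enone–cycloalkene [2+2] photocycloaddition, here with a cyclobutene. The one ring closed is the cyclobutane C5–C4–C1–C10, formed stepwise (first C–C bond, then four-membered ring closure of the diradical), which completes the bicyclo[2.2.0]hexane. Head-to-tail orientation (C5–C4, C10–C1) is the normal outcome for an electron-rich alkene and is reinforced here because the reverse orientation would have to join the two fully substituted carbons C10 and C4. C1 and C4 are cis because they come from a ring alkene; cis fusion at C5/C10 and the anti disposition of the two outer rings follow the usual cis,anti,cis preference of cycloalkene adducts, and closure at the opposite face of C10 (trans fusion) would have to pass the axial C8 silyl ether. That axial silyl ether also shields one enone face, so the alkene should enter syn to H7 and give 14; any adduct formed on the silyl ether face is removed by chromatography at this stage. The face matters even though C1, C4, C5 and C10 all become sp2 later: in 14 the C5–C4 bond is axial on the lactone-locked six-membered ring, the arrangement from which the diyl of step 10 reaches its chair with C6 equatorial and C9 axial while the carbocycle keeps its own chair, whereas addition on the other face would demand a diyl chair with C6 axial and would lead towards the 4Z,1(10)E isomer. The α-methylene lactone should stay a spectator: it does not absorb at this wavelength, its triplet is expected to lie above that of the enone, and the trans ring fusion holds C11=C13 away from C5=C10, so the internal [2+2] that free carvone undergoes is geometrically excluded.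

Step 10
Reactants: 14 the photoadduct
Product: 15 (1(10)Z,4E)-8-[tert-butyl(dimethyl)silyl]oxy-9-oxogermacra-1(10),4,11(13)-trien-12,6-olide (6R,7S,8S)
Conditions: flash vacuum thermolysis, quartz tube, ca. 400–450 °C, 10^-2 mbar, millisecond contact, trap at −78 °C
Reagents that add atoms: none
Why: Thermal cycloreversion of a bicyclo[2.2.0]hexane: strain-driven homolysis of C1–C4 gives a cyclohexane-1,4-diyl, and scission of C5–C10 (the weaker, more substituted bond, giving the enone) yields the cis,trans-cyclodeca-1,5-diene. From 14 the diyl chair has C6 equatorial (hence 4E) and C9 axial with C14 equatorial (hence 1(10)Z); short contact time is meant to stop the product before Cope rearrangement.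

Step 11
Reactants: 15 the silyl ether dienone
Product: 16 (1(10)Z,4E)-8-hydroxy-9-oxogermacra-1(10),4,11(13)-trien-12,6-olide (configuration unchanged; CIP labels 6R,7R,8S)
Conditions: HF·pyridine, pyridine, THF, 0 °C → rt
Reagents that add atoms: none
Why: Buffered fluoride cleaves the secondary silyl ether under weakly acidic, non-basic conditions, so the C8 centre (α to the ketone), the α-methylene lactone and the 1,5-diene are preserved.

Step 12
Reactants: 17 3-methylbut-3-en-1-ol
Product: 18 2-[(2R)-2-methyloxiran-2-yl]ethan-1-ol
Conditions: Hf(OtBu)4 (cat.), chiral C2-symmetric bis-hydroxamic acid ligand (antipode that delivers the R epoxide), cumene hydroperoxide, DMPU, 4 Å MS, toluene, 0 °C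
Reagents that add atoms: cumene hydroperoxide, CC(C)(OO)c1ccccc1
Why: Hydroxyl-directed catalytic asymmetric epoxidation of a 1,1-disubstituted homoallylic alcohol: the alcohol binds to the metal centre of the Hf(OtBu)4–ligand complex and the chiral ligand selects the alkene face.

Step 13
Reactants: 18 the epoxy alcohol
Product: 19 2-[(2R)-2-methyloxiran-2-yl]acetic acid
Conditions: TEMPO (cat.), NaOCl (cat.), NaClO2, MeCN/phosphate buffer (pH 6.7), rt; cold extraction, used at once
Reagents that add atoms: sodium chlorite, [Na+].[O-]Cl=O
Why: Oxoammonium/chlorite oxidation at near-neutral pH takes the primary alcohol through the aldehyde to the acid without exposing the 2,2-disubstituted epoxide to acid or base; the quaternary centre is not involved.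

Step 14
Reactants: 16 the ketol; 19 the epoxy acid
Product: 20 (1(10)Z,4E)-9-oxo-8-{2-[(2R)-2-methyloxiran-2-yl]acetoxy}germacra-1(10),4,11(13)-trien-12,6-olide (6R,7S,8S)
Conditions: DIC, DMAP (0.1 equiv), CH2Cl2, −10 → 0 °C
Reagents that add atoms: none
Why: Steglich-type carbodiimide esterification under near-neutral conditions with only catalytic DMAP, chosen to limit enolisation at C8 and base-induced opening of the β,γ-epoxy acyl unit; the C8–O bond is not broken, so configuration is retained.

Step 15
Reactants: 20 the keto ester
Product: 21 CNP0284481.1, (1(10)Z,4E)-9-hydroxy-8-{2-[(2R)-2-methyloxiran-2-yl]acetoxy}germacra-1(10),4,11(13)-trien-12,6-olide (6R,7S,8S,9R)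
Conditions: Zn(BH4)2, Et2O, −30 °C; aq. NH4Cl
Reagents that add atoms: none
Why: Zn(BH4)2 reduces the enone carbonyl 1,2 under neutral conditions and leaves esters, epoxide and α-methylene lactone alone. Zinc is expected to bridge the C9 carbonyl and the C8 acyloxy group, and hydride from the ring periphery on the side of H8 (Cram-chelate sense) gives the 8,9-erythro relationship, that is 9R.

## Compound list

1 | (S)-(+)-carvone | CC1=CC[C@@H](CC1=O)C(C)=C | starting material
2 | (5S)-5-(3-chloroprop-1-en-2-yl)-2-methylcyclohex-2-en-1-one | CC1=CC[C@@H](CC1=O)C(=C)CCl | intermediate
3 | 2-[(1S)-4-methyl-5-oxocyclohex-3-en-1-yl]prop-2-enal | CC1=CC[C@@H](CC1=O)C(=C)C=O | intermediate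
4 | 2-[(1S)-4-methyl-5-oxocyclohex-3-en-1-yl]prop-2-enoic acid | CC1=CC[C@@H](CC1=O)C(=C)C(=O)O | intermediate
5 | trimethylsilyl 2-[(1R)-4-methyl-5-(trimethylsilyloxy)cyclohexa-2,4-dien-1-yl]prop-2-enoate | CC1=C(O[Si](C)(C)C)C[C@H](C=C1)C(=C)C(=O)O[Si](C)(C)C | intermediate
6 | C5–C6 epoxide of 5, oxygen anti to the side chain (not isolated) | CC1=C(O[Si](C)(C)C)C[C@@H](C(=C)C(=O)O[Si](C)(C)C)[C@@H]2O[C@H]12 | intermediate
7 | 2-[(1S,2R)-2-hydroxy-4-methyl-5-oxocyclohex-3-en-1-yl]prop-2-enoic acid (not isolated) | O[C@@H]1C=C(C)C(=O)C[C@H]1C(=C)C(=O)O | intermediate
8 | (3aS,7aR)-6-methyl-3-methylidene-3a,4-dihydro-1-benzofuran-2,5(3H,7aH)-dione | C=C1C(=O)O[C@@H]2C=C(C)C(=O)C[C@@H]12 | intermediate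
9 | (3aS,7aR)-5-[tert-butyl(dimethyl)silyl]oxy-6-methyl-3-methylidene-3a,7a-dihydro-1-benzofuran-2(3H)-one | C=C1C(=O)O[C@@H]2C=C(C)C(O[Si](C)(C)C(C)(C)C)=C[C@@H]12 | intermediate
10 | C8–C9 silyloxy epoxide of 9, oxygen cis to C11 (not isolated) | C=C1C(=O)O[C@@H]2C=C(C)[C@@]3(O[Si](C)(C)C(C)(C)C)O[C@H]3[C@@H]12 | intermediate
11 | (3aS,4S,7aR)-4-[tert-butyl(dimethyl)silyl]oxy-6-methyl-3-methylidene-3a,4-dihydro-1-benzofuran-2,5(3H,7aH)-dione | C=C1C(=O)O[C@@H]2C=C(C)C(=O)[C@@H](O[Si](C)(C)C(C)(C)C)[C@@H]12 | intermediate
12 | methylenecyclobutane | C=C1CCC1 | starting material
13 | 1-methylcyclobutene | CC1=CCC1 | intermediate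
14 | cis,anti,cis photoadduct, cyclobutane anti to the C8 silyl ether | C=C1C(=O)O[C@@H]2[C@@H]3[C@@]4(C)CC[C@H]4[C@]3(C)C(=O)[C@@H](O[Si](C)(C)C(C)(C)C)[C@@H]12 | intermediate
15 | (1(10)Z,4E)-8-[tert-butyl(dimethyl)silyl]oxy-9-oxogermacra-1(10),4,11(13)-trien-12,6-olide | C=C1C(=O)O[C@@H]2/C=C(\C)CC/C=C(/C)C(=O)[C@@H](O[Si](C)(C)C(C)(C)C)[C@@H]12 | intermediate
16 | (1(10)Z,4E)-8-hydroxy-9-oxogermacra-1(10),4,11(13)-trien-12,6-olide | C=C1C(=O)O[C@@H]2/C=C(\C)CC/C=C(/C)C(=O)[C@@H](O)[C@@H]12 | intermediate
17 | 3-methylbut-3-en-1-ol | CC(=C)CCO | starting material
18 | 2-[(2R)-2-methyloxiran-2-yl]ethan-1-ol | OCC[C@]1(C)CO1 | intermediate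
19 | 2-[(2R)-2-methyloxiran-2-yl]acetic acid | OC(=O)C[C@]1(C)CO1 | intermediate
20 | (1(10)Z,4E)-9-oxo-8-{2-[(2R)-2-methyloxiran-2-yl]acetoxy}germacra-1(10),4,11(13)-trien-12,6-olide | C=C1C(=O)O[C@@H]2/C=C(\C)CC/C=C(/C)C(=O)[C@@H](OC(=O)C[C@]3(C)CO3)[C@@H]12 | intermediate
21 | CNP0284481.1 | C=C1C(=O)O[C@@H]2/C=C(\C)CC/C=C(/C)[C@@H](O)[C@@H](OC(=O)C[C@]3(C)CO3)[C@@H]12 | target

Total step count: 15. Longest linear sequence: 12 (steps 1–7, 9, 10, 11, 14, 15).

Least certain steps

Step 9 (key step).
- Most likely to go wrong: capture of the triplet by a trisubstituted alkene at an α-methylated enone is slow, which lets side channels compete. These are head-to-head orientation, closure to the trans-fused ring, entry of the alkene on the silyl-ether face and, above all, consumption of the α-methylene lactone by radical oligomerisation or sensitised addition of the cyclobutene across C11=C13.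
- Fallback (sets out from 11, rejoins at 15): C11=C13 is masked before irradiation. Conjugate addition of thiophenol (PhSH, Et3N cat.) to 11 gives the 13-phenylthio-11,13-dihydro lactone F1. Irradiation with 13 as in step 9 gives the masked photoadduct F2. mCPBA (1 equiv, −78 °C) gives the sulfoxide F3. Flash thermolysis of F3 combines sulfoxide syn-elimination, which restores C11=C13, with the cycloreversion and delivers 15.

Step 4.
- Most likely to go wrong: silylation stops at the kinetic cross-conjugated dienol ether (loss of the α′ proton at C8) instead of equilibrating to the linearly conjugated one, because both are cyclohexa-1,3-dienes of similar stability.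
- Fallback (sets out from 4, rejoins at 7): regiocontrol is handed to an equilibrating metal dienolate. KOtBu (2.2 equiv, tBuOH/THF, 0 °C) gives the linearly conjugated potassium dienolate, and inverse quench into cold aqueous AcOH protonates C10 to give the β,γ-unsaturated keto acid F4. mCPBA in a NaHCO3-buffered two-phase system gives the ring epoxide anti to the side chain, epoxy keto acid F5. Et3N opens it by E1cB elimination to 7, which is lactonised to 8 as in step 5.

Step 5.
- Most likely to go wrong: oxygen transfer to the tetrasubstituted enol-ether double bond (oxygenation at C10) or to the face syn to the side chain, and acid-induced dehydration of the γ-hydroxy enone.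
- Fallback (sets out from 5, rejoins at 7): photooxygenation replaces epoxidation. Singlet oxygen (O2, hν, tetraphenylporphyrin, CH2Cl2, −78 °C) can add to the cisoid diene only across C6 and C9 and gives the bicyclic endoperoxide F6. Thiourea in MeOH reduces the O–O bond, and collapse of the silyl hemiketal and methanolysis of the silyl ester give 7.

Step 7.
- Most likely to go wrong: poor facial selectivity, with oxygen delivered syn to H7 (equatorial, trans to C11), since the preference for axial attack rests on torsional effects only; aromatisation of 9 by loss of the C6 carboxylate before it is oxidised is a second concern.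
- Fallback (sets out from 9 through the unwanted epimer, rejoins at 11): the C8-epimeric silyl ether F7 is desilylated (HF·pyridine) to the trans ketol F8. Mitsunobu reaction with formic acid (PPh3, DIAD) inverts the activated α-ketol carbon and gives the cis formate F9. KHCO3 in MeOH at 0 °C frees the cis ketol F10, and TBSOTf/2,6-lutidine gives 11.

Step 10.
- Most likely to go wrong: the diyl partitions towards the 4Z,1(10)E isomer or towards the cis-divinylcyclohexane (directly by C2–C3 scission or by Cope rearrangement of 15). The 1,3-diaxial contact between C14 and the C8 silyl ether in the diyl pushes the lactone-bearing ring out of its chair.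
- Fallback (sets out from 14, rejoins at 16): the order of desilylation and thermolysis is exchanged. HF·pyridine converts 14 into the tricyclic ketol F11, in which that contact is much smaller, and its flash thermolysis gives 16 directly.

Step 15.
- Most likely to go wrong: hydride delivery to the other face of C9, because an acyloxy group binds zinc only weakly and the conformation of the ten-membered enone is not known; acyl shift from O8 to O9 in the product is a second concern.
- Fallback (sets out from 16, rejoins at 21): C9 is set on the free ketol, where zinc chelation is strongest. Zn(BH4)2 reduces 16 to the 8,9-erythro diol F12. The allylic O9, which lies on the ring periphery away from the lactone fusion, is expected to be silylated first (TESCl, imidazole, −40 °C) and gives the 9-O-triethylsilyl ether F13. Acylation with 19 as in step 14 gives the silylated ester F14, and HF·pyridine removes the triethylsilyl group to give 21.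

## Further compounds

F1 | step 9 | 13-phenylthio-11,13-dihydro derivative of 11 (C11 epimers) | c1ccc(SCC2C(=O)O[C@@H]3C=C(C)C(=O)[C@@H](O[Si](C)(C)C(C)(C)C)[C@@H]23)cc1
F2 | step 9 | photoadduct of F1 with 13 (cyclobutane anti to the silyl ether) | c1ccc(SCC2C(=O)O[C@@H]3[C@@H]4[C@@]5(C)CC[C@H]5[C@]4(C)C(=O)[C@@H](O[Si](C)(C)C(C)(C)C)[C@@H]23)cc1
F3 | step 9 | sulfoxide of F2 | O=S(CC1C(=O)O[C@@H]2[C@@H]3[C@@]4(C)CC[C@H]4[C@]3(C)C(=O)[C@@H](O[Si](C)(C)C(C)(C)C)[C@@H]12)c1ccccc1
F4 | step 4 | 2-[(1R)-4-methyl-5-oxocyclohex-2-en-1-yl]prop-2-enoic acid (C10 epimers) | CC1C=C[C@@H](CC1=O)C(=C)C(=O)O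
F5 | step 4 | C5–C6 epoxide of F4, oxygen anti to the side chain | CC1[C@H]2O[C@H]2[C@@H](CC1=O)C(=C)C(=O)O
F6 | step 5 | C6,C9-endoperoxide of 5, peroxide bridge anti to the side chain | CC1=C[C@H]2OO[C@]1(O[Si](C)(C)C)C[C@H]2C(=C)C(=O)O[Si](C)(C)C
F7 | step 7 | C8 epimer of 11 (silyl ether trans to C11) | C=C1C(=O)O[C@@H]2C=C(C)C(=O)[C@H](O[Si](C)(C)C(C)(C)C)[C@@H]12
F8 | step 7 | trans ketol (C8 hydroxyl trans to C11) | C=C1C(=O)O[C@@H]2C=C(C)C(=O)[C@H](O)[C@@H]12
F9 | step 7 | cis formate (C8 formyloxy cis to C11) | C=C1C(=O)O[C@@H]2C=C(C)C(=O)[C@@H](OC=O)[C@@H]12
F10 | step 7 | cis ketol (C8 hydroxyl cis to C11) | C=C1C(=O)O[C@@H]2C=C(C)C(=O)[C@@H](O)[C@@H]12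
F11 | step 10 | desilylated photoadduct (8-hydroxy analogue of 14) | C=C1C(=O)O[C@@H]2[C@@H]3[C@@]4(C)CC[C@H]4[C@]3(C)C(=O)[C@@H](O)[C@@H]12
F12 | step 15 | (1(10)Z,4E)-8,9-dihydroxygermacra-1(10),4,11(13)-trien-12,6-olide, 8,9-erythro | C=C1C(=O)O[C@@H]2/C=C(\C)CC/C=C(/C)[C@@H](O)[C@@H](O)[C@@H]12
F13 | step 15 | 9-O-triethylsilyl ether of F12 | C=C1C(=O)O[C@@H]2/C=C(\C)CC/C=C(/C)[C@@H](O[Si](CC)(CC)CC)[C@@H](O)[C@@H]12
F14 | step 15 | 9-O-triethylsilyl ether of 21 | C=C1C(=O)O[C@@H]2/C=C(\C)CC/C=C(/C)[C@@H](O[Si](CC)(CC)CC)[C@@H](OC(=O)C[C@]3(C)CO3)[C@@H]12
A1 | alternative 1 | seco-8,9 dialdehyde with saturated lactone | O=C[C@H]1CC(=O)O[C@@H]1/C=C(\C)CC/C=C(/C)C=O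
A2 | alternative 1 | ten-membered lactone C8,C9-diol | C1C(=O)O[C@@H]2/C=C(\C)CC/C=C(/C)[C@@H](O)[C@@H](O)[C@@H]12
A3 | alternative 2 | cis-1-vinyl-2-isopropenylcyclohexanol with acetonide, PMB ether and silyloxyethyl chain | COc1ccc(CO[C@@H]2[C@H](C(C)=C)[C@](O)(C=C)[C@H]3OC(C)(C)O[C@H]3[C@H]2CCO[Si](C)(C)C(C)(C)C)cc1
A4 | alternative 2 | ten-membered C10 enol triflate | COc1ccc(CO[C@@H]2/C=C(\C)CC/C=C(/OS(=O)(=O)C(F)(F)F)[C@H]3OC(C)(C)O[C@H]3[C@H]2CCO[Si](C)(C)C(C)(C)C)cc1
A5 | alternative 3 | seco-9,10 Z-alkenyl iodide aldehyde with C8 triethylsilyl ether | C=C1C(=O)O[C@H](/C=C(\C)CC/C=C(/C)I)[C@H]1[C@H](O[Si](CC)(CC)CC)C=O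
A6 | alternative 3 | ten-membered α-methylene lactone, C9 hydroxyl free, C8 triethylsilyl ether | C=C1C(=O)O[C@@H]2/C=C(\C)CC/C=C(/C)[C@@H](O)[C@@H](O[Si](CC)(CC)CC)[C@@H]12
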